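**Retrosynthetic overview**
- Numbering: lactone C1(=O), C2H=, C3(CH2OH), stereocentre C4, then C5H2, C6H=C7(CH2OH)–C8H2 and the chain. The strategy rests on the unit O(lactone)–C4–C5–C6=C7. Joined on paper from O to C7, it is a 2-substituted 2,3-dihydrofuran (O1, C2 = C4, C3 = C5, C4=C5 = C6=C7), so a five-membered ring can dictate the Z geometry of this acyclic olefin.
- Key disconnection: C7–C8 and C7–CH2O, both made in one flask. The C7-lithiated dihydrofuran joins a homofarnesyl cuprate, a copper-to-carbon 1,2-shift opens the ring to the C4 alkoxide, and PMBOCH2Cl traps the alkenylcuprate.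
- Rings: the dihydrofuran comes from the γ-lactone ring of (R)-5-oxotetrahydrofuran-2-carboxylic acid, which also supplies C4, and it is opened in the key step. The butenolide, the only ring of the target, is closed afterwards from the C4-hydroxy C3-ketone with Ph3P=C=C=O (O–C1 and C2=C3).
- Chain: (2E,6E)-farnesol is ω-hydroxylated with SeO2 and extended by one carbon (PhSCH2Li, then MeI/NaI) to the homofarnesyl iodide.
- Masking: C3 travels as an acyclic dimethyl ketal, the two outer hydroxyls as TIPS ethers and the C7 CH2OH as a PMB ether. They are released by mild acid, DDQ and HF·pyridine.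

Key step: step 17

Remark on the chemistry (assumption): commercial 1 and 11 are taken as enantiomerically and geometrically pure; two equivalents of iodide 20 are used per dihydrofuran 10 because only one ligand of the homocuprate migrates; target numbering (C1–C8) is used throughout.

**Step 1**
Reactants: 1 (R)-5-oxotetrahydrofuran-2-carboxylic acid
Product: 2 (R)-5-oxotetrahydrofuran-2-carbonyl chloride
Conditions: (COCl)2, DMF (cat.), CH2Cl2, 0 °C → rt
Reagents that add atoms: oxalyl chloride O=C(Cl)C(=O)Cl
Why: Vilsmeier-type acyl chloride formation needs no base, so the α-acyloxy stereocentre C4 is not touched.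

**Step 2**
Reactants: 2 (R)-5-oxotetrahydrofuran-2-carbonyl chloride
Product: 3 (R)-5-(2-diazoacetyl)dihydrofuran-2(3H)-one
Conditions: CH2N2 (excess), Et2O, 0 °C
Reagents that add atoms: diazomethane C=[N+]=[N-]
Why: Acylation of diazomethane (first stage of the Arndt–Eistert sequence) adds the CH2O carbon on C3, and excess diazomethane instead of an amine takes up HCl, which avoids ketene formation and loss of configuration at C4.

**Step 3**
Reactants: 3 (R)-5-(2-diazoacetyl)dihydrofuran-2(3H)-one
Product: 5 (R)-5-(2-hydroxyacetyl)dihydrofuran-2(3H)-one, via trifluoroacetoxymethyl ketone 4 (not isolated)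
Conditions: CF3CO2H, CH2Cl2, 0 °C; evaporate; MeOH, rt
Reagents that add atoms: trifluoroacetic acid OC(=O)C(F)(F)F
Why: Protonation of the diazoketone, SN2 capture of the diazonium ion by trifluoroacetate and neutral methanolysis of the labile ester should give the ketol at or below room temperature with only volatile by-products, so the enolisable C4 never meets hot acid or base.

**Step 4**
Reactants: 5 (R)-5-(2-hydroxyacetyl)dihydrofuran-2(3H)-one
Product: 6 (R)-5-[2-(triisopropylsilyloxy)acetyl]dihydrofuran-2(3H)-one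
Conditions: TIPSCl, imidazole, DMF, 0 °C → rt
Reagents that add atoms: triisopropylsilyl chloride CC(C)[Si](Cl)(C(C)C)C(C)C
Why: This is a standard silylation of a primary alcohol, and TIPS is chosen because it offers tert-butyllithium no Si–CH3 or benzylic C–H in step 17 and outlasts the mild acid of step 18.

**Step 5**
Reactants: 6 (R)-5-[2-(triisopropylsilyloxy)acetyl]dihydrofuran-2(3H)-one
Product: 7 (R)-5-[1,1-dimethoxy-2-(triisopropylsilyloxy)ethyl]dihydrofuran-2(3H)-one
Conditions: MeOSiMe3 (4 equiv), TMSOTf (0.1 equiv), CH2Cl2, −78 → −20 °C; pyridine quench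
Reagents that add atoms: methoxytrimethylsilane CO[Si](C)(C)C
Why: Noyori-type aprotic ketalisation, driven by formation of hexamethyldisiloxane, works cold and without methanol or protic acid, so the lactone stays closed and C4 is not enolised; the acyclic ketal is used because the two flanking C–O bonds retard ionisation so strongly that a dioxolane at this carbon could not be hydrolysed later without loss of the silyl ethers.

**Step 6**
Reactants: 7 (R)-5-[1,1-dimethoxy-2-(triisopropylsilyloxy)ethyl]dihydrofuran-2(3H)-one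
Product: 8 (5R)-5-[1,1-dimethoxy-2-(triisopropylsilyloxy)ethyl]tetrahydrofuran-2-ol (mixture of anomers)
Conditions: DIBAL-H (1.1 equiv), CH2Cl2, −78 °C; Rochelle salt
Reagents that add atoms: none
Why: Partial reduction of a γ-lactone at −78 °C stops at the aluminium hemiacetal, and the new anomeric centre forms as a mixture that step 7 destroys.

**Step 7**
Reactants: 8 (5R)-5-[1,1-dimethoxy-2-(triisopropylsilyloxy)ethyl]tetrahydrofuran-2-ol
Product: 10 (R)-2-[1,1-dimethoxy-2-(triisopropylsilyloxy)ethyl]-2,3-dihydrofuran, via anomeric mesylate 9 (not isolated)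
Conditions: MsCl, Et3N (excess), CH2Cl2, −40 °C → reflux; Et3N-deactivated silica
Reagents that add atoms: none
Why: Anomeric mesylation and loss of methanesulfonate with excess amine is the usual lactol-to-cyclic-enol-ether dehydration; only the C6 hydrogens are β to the leaving group, and the basic medium protects both the enol ether and the ketal.

**Step 8**
Reactants: 11 (2E,6E)-farnesol
Product: 12 (2E,6E)-farnesyl acetate
Conditions: Ac2O, pyridine, DMAP (cat.), CH2Cl2, 0 °C → rt
Reagents that add atoms: acetic anhydride CC(=O)OC(C)=O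
Why: Acetylation masks the allylic alcohol and makes the proximal olefin the least electron-rich of the three, which directs step 9 to the far end.

**Step 9**
Reactants: 12 (2E,6E)-farnesyl acetate
Product: 13 (2E,6E,10E)-12-hydroxy-3,7,11-trimethyldodeca-2,6,10-trien-1-yl acetate
Conditions: SeO2 (cat.), t-BuOOH, salicylic acid (cat.), CH2Cl2, 0 °C → rt, stopped at partial conversion
Reagents that add atoms: selenium dioxide O=[Se]=O; tert-butyl hydroperoxide CC(C)(C)OO
Why: Catalytic Riley allylic oxidation (ene reaction, then [2,3]-sigmatropic shift) prefers the terminal, most electron-rich trisubstituted olefin, and its cyclic transition state delivers the (E)-allylic alcohol.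

**Step 10**
Reactants: 13 (2E,6E,10E)-12-hydroxy-3,7,11-trimethyldodeca-2,6,10-trien-1-yl acetate
Product: 14 (2E,6E,10E)-3,7,11-trimethyl-12-(triisopropylsilyloxy)dodeca-2,6,10-trien-1-yl acetate
Conditions: TIPSCl, imidazole, DMF, rt
Reagents that add atoms: triisopropylsilyl chloride CC(C)[Si](Cl)(C(C)C)C(C)C
Why: Routine silylation; a primary allylic TBS ether would be solvolysed at about the same rate as the ketal in step 18, whereas TIPS should survive that step and the alkyllithium chemistry.

**Step 11**
Reactants: 14 (2E,6E,10E)-3,7,11-trimethyl-12-(triisopropylsilyloxy)dodeca-2,6,10-trien-1-yl acetate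
Product: 15 (2E,6E,10E)-3,7,11-trimethyl-12-(triisopropylsilyloxy)dodeca-2,6,10-trien-1-ol
Conditions: K2CO3 (cat.), MeOH, rt
Reagents that add atoms: none
Why: Base-catalysed transesterification removes the acetate and leaves the TIPS ether intact.

**Step 12**
Reactants: 15 (2E,6E,10E)-3,7,11-trimethyl-12-(triisopropylsilyloxy)dodeca-2,6,10-trien-1-ol
Product: 17 [(2E,6E,10E)-12-bromo-2,6,10-trimethyldodeca-2,6,10-trienyl]oxytriisopropylsilane, via allylic mesylate 16 (not isolated)
Conditions: MsCl, Et3N, THF, −45 °C; LiBr, THF, 0 °C; used crude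
Reagents that add atoms: lithium bromide [Li+].[Br-]
Why: Mesylation followed by cold SN2 displacement with bromide is the standard farnesyl bromide preparation and avoids allylic transposition and E/Z scrambling.

**Step 13**
Reactants: 17 [(2E,6E,10E)-12-bromo-2,6,10-trimethyldodeca-2,6,10-trienyl]oxytriisopropylsilane
Product: 18 triisopropyl{[(2E,6E,10E)-2,6,10-trimethyl-13-(phenylthio)trideca-2,6,10-trienyl]oxy}silane
Conditions: PhSMe, n-BuLi, DABCO, THF, 0 °C; then 17, −78 °C → rt
Reagents that add atoms: thioanisole (as its lithio derivative) CSc1ccccc1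
Why: SN2 alkylation of the sulfur-stabilised carbanion PhSCH2Li by the primary allylic bromide adds the single carbon C8 without touching the olefins.

**Step 14**
Reactants: 18 triisopropyl{[(2E,6E,10E)-2,6,10-trimethyl-13-(phenylthio)trideca-2,6,10-trienyl]oxy}silane
Product: 20 [(2E,6E,10E)-13-iodo-2,6,10-trimethyltrideca-2,6,10-trienyl]oxytriisopropylsilane, via methylphenylsulfonium iodide 19 (not isolated)
Conditions: MeI (excess), NaI, CaCO3, DMF, 75 °C, sealed vessel
Reagents that add atoms: methyl iodide CI; sodium iodide [Na+].[I-]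
Why: S-methylation turns the sulfide into a leaving group, and iodide displaces it at the primary C8 (attack at methyl only regenerates 18), which is the established sulfide-to-iodide end of this one-carbon homologation of allylic halides.

**Step 15**
Reactants: 21 4-methoxybenzyl alcohol
Product: 22 4-methoxybenzyl methylthiomethyl ether
Conditions: NaH, ClCH2SMe, NaI (cat.), DME, 0 °C → rt
Reagents that add atoms: chloromethyl methyl sulfide CSCCl
Why: Williamson-type O-alkylation of the alkoxide gives the O,S-acetal under basic conditions that the acid-labile benzylic alcohol tolerates.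

**Step 16**
Reactants: 22 4-methoxybenzyl methylthiomethyl ether
Product: 23 4-methoxybenzyl chloromethyl ether
Conditions: SO2Cl2, CH2Cl2, −78 °C; evaporate, azeotrope with toluene, use at once
Reagents that add atoms: sulfuryl chloride O=S(=O)(Cl)Cl
Why: Chlorinolysis of the O,S-acetal (chlorosulfonium ion, then oxocarbenium ion, then chloride) gives the α-chloro ether without the HCl/formaldehyde conditions that would ionise the PMB alcohol.

**Step 17**
Reactants: 10 (R)-2-[1,1-dimethoxy-2-(triisopropylsilyloxy)ethyl]-2,3-dihydrofuran; 20 [(2E,6E,10E)-13-iodo-2,6,10-trimethyltrideca-2,6,10-trienyl]oxytriisopropylsilane (2 equiv); 23 4-methoxybenzyl chloromethyl ether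
Product: 29 (3R,5Z,9E,13E,17E)-2,2-dimethoxy-6-[(4-methoxybenzyloxy)methyl]-10,14,18-trimethyl-1,19-bis(triisopropylsilyloxy)nonadeca-5,9,13,17-tetraen-3-ol, via 5-lithiodihydrofuran 24 (not isolated), via homofarnesyllithium 25 (not isolated), via lithium homocuprate 26 (not isolated), via dihydrofuranyl ate complex 27 (not isolated), via ring-opened alkenylcuprate 28 (not isolated)
Conditions: 20, t-BuLi (2 equiv per iodide), Et2O, −78 °C → rt → −78 °C; CuBr·SMe2 (1 equiv), Et2O–Me2S, −78 → −30 °C; 10, t-BuLi (1.05 equiv), THF, −78 → 0 °C, cannulated in at −78 °C; → rt; 23 (2 equiv), −78 → −20 °C; aq NH4Cl–NH3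
Reagents that add atoms: none
Why: tert-Butyllithium removes the vinylic C7–H next to the ring oxygen of 10, and 24 adds to homocuprate 26 to give the α-alkoxyalkenyl ate complex 27, in which one C8 alkyl ligand shifts from copper to C7 anti to the departing C7–O bond (inversion at the sp2 carbon), so the dihydrofuran opens to the C4 lithium alkoxide and copper sits cis to C5 in 28. The alkenyl–copper bond of 28 is then alkylated by the α-chloro ether 23 (oxidative addition, reductive elimination) with retention, which places CH2OPMB cis to C5. The closest known reactions are the copper-mediated 1,2-metallate rearrangement of 5-lithio-2,3-dihydrofurans with homoallylic cuprates and methyl iodide trapping, used for iterative isoprenoid chain building, and the alkoxymethylation of carbocupration-derived alkenylcopper reagents with chloromethyl ethers. No ring is closed (one is opened) and no sp3 stereocentre is made: the C4–O bond is never touched, so C4 passes through unchanged, and the Z geometry of C6=C7 follows from the ring, which enforces inversion for the migrating group and retention for the electrophile. The step needs C- over O-alkylation and alkenyl over alkyl ligand transfer: the C4 alkoxide is a secondary lithium alkoxide next to the fully substituted ketal carbon and is aggregated in ether–dimethyl sulfide at low temperature without polar cosolvent, and sp2 ligands couple faster than sp3 ligands from the copper(III) intermediate. The dimethyl ketal and the TIPS ethers offer the organometallics no acidic or electrophilic site.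

**Step 18**
Reactants: 29 (3R,5Z,9E,13E,17E)-2,2-dimethoxy-6-[(4-methoxybenzyloxy)methyl]-10,14,18-trimethyl-1,19-bis(triisopropylsilyloxy)nonadeca-5,9,13,17-tetraen-3-ol
Product: 30 (3R,5Z,9E,13E,17E)-3-hydroxy-6-[(4-methoxybenzyloxy)methyl]-10,14,18-trimethyl-1,19-bis(triisopropylsilyloxy)nonadeca-5,9,13,17-tetraen-2-one
Conditions: TsOH·H2O (0.1 equiv), acetone–H2O 9:1, rt; NaHCO3 quench; used promptly
Reagents that add atoms: water O
Why: In this acid-catalysed ketal hydrolysis the deactivated acyclic ketal should behave like an ordinary dioxolane and ionise well before primary TIPS ethers or the allylic PMB ether are solvolysed, and the dilute acid at room temperature is too mild to enolise the α-ketol at C4.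

**Step 19**
Reactants: 30 (3R,5Z,9E,13E,17E)-3-hydroxy-6-[(4-methoxybenzyloxy)methyl]-10,14,18-trimethyl-1,19-bis(triisopropylsilyloxy)nonadeca-5,9,13,17-tetraen-2-one
Product: 32 (R)-5-[(2Z,6E,10E,14E)-3-[(4-methoxybenzyloxy)methyl]-7,11,15-trimethyl-16-(triisopropylsilyloxy)hexadeca-2,6,10,14-tetraenyl]-4-(triisopropylsilyloxymethyl)furan-2(5H)-one, via ester ylide 31 (not isolated)
Conditions: Ph3P=C=C=O (1.3 equiv), toluene, 90 °C
Reagents that add atoms: (triphenylphosphoranylidene)ketene O=C=C=P(c1ccccc1)(c1ccccc1)c1ccccc1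
Why: The only free hydroxyl (C4–OH) adds to the Bestmann ylide to give the ester-stabilised phosphorane 31, which closes the five-membered ring by intramolecular Wittig olefination of the electron-poor C3 ketone under neutral conditions, so C4 keeps its configuration.

**Step 20**
Reactants: 32 PMB-protected bis-TIPS butenolide
Product: 33 (R)-5-[(2Z,6E,10E,14E)-3-(hydroxymethyl)-7,11,15-trimethyl-16-(triisopropylsilyloxy)hexadeca-2,6,10,14-tetraenyl]-4-(triisopropylsilyloxymethyl)furan-2(5H)-one
Conditions: DDQ (1.3 equiv), CH2Cl2–pH 7 buffer 10:1, 0 °C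
Reagents that add atoms: none
Why: In this oxidative PMB cleavage DDQ abstracts hydride from the electron-rich benzylic position, and at 0 °C in buffer the silyl-protected allylic positions, the trisubstituted olefins and the butenolide should not compete.

**Step 21**
Reactants: 33 bis-TIPS butenolide with free C7 hydroxymethyl group
Product: 34 hippolide F, (R)-4-(hydroxymethyl)-5-[(2Z,6E,10E,14E)-16-hydroxy-3-(hydroxymethyl)-7,11,15-trimethylhexadeca-2,6,10,14-tetraenyl]furan-2(5H)-one
Conditions: HF·pyridine, pyridine, THF, 0 °C → rt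
Reagents that add atoms: none
Why: Buffered fluoride desilylation removes both primary TIPS ethers without the basicity of TBAF, which could deprotonate the acidic C4–H of the butenolide and racemise it.

**Compound list**
1 | (R)-5-oxotetrahydrofuran-2-carboxylic acid | O=C1CC[C@H](C(=O)O)O1 | starting material
2 | (R)-5-oxotetrahydrofuran-2-carbonyl chloride | O=C1CC[C@H](C(=O)Cl)O1 | intermediate
3 | (R)-5-(2-diazoacetyl)dihydrofuran-2(3H)-one | O=C1CC[C@H](C(=O)C=[N+]=[N-])O1 | intermediate
4 | 2-oxo-2-[(R)-5-oxotetrahydrofuran-2-yl]ethyl trifluoroacetate (not isolated) | O=C1CC[C@H](C(=O)COC(=O)C(F)(F)F)O1 | intermediate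
5 | (R)-5-(2-hydroxyacetyl)dihydrofuran-2(3H)-one | O=C1CC[C@H](C(=O)CO)O1 | intermediate
6 | (R)-5-[2-(triisopropylsilyloxy)acetyl]dihydrofuran-2(3H)-one | O=C1CC[C@H](C(=O)CO[Si](C(C)C)(C(C)C)C(C)C)O1 | intermediate
7 | (R)-5-[1,1-dimethoxy-2-(triisopropylsilyloxy)ethyl]dihydrofuran-2(3H)-one | O=C1CC[C@H](C(OC)(OC)CO[Si](C(C)C)(C(C)C)C(C)C)O1 | intermediate
8 | (5R)-5-[1,1-dimethoxy-2-(triisopropylsilyloxy)ethyl]tetrahydrofuran-2-ol, anomer mixture | OC1CC[C@H](C(OC)(OC)CO[Si](C(C)C)(C(C)C)C(C)C)O1 | intermediate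
9 | anomeric methanesulfonate of 8 (not isolated) | CS(=O)(=O)OC1CC[C@H](C(OC)(OC)CO[Si](C(C)C)(C(C)C)C(C)C)O1 | intermediate
10 | (R)-2-[1,1-dimethoxy-2-(triisopropylsilyloxy)ethyl]-2,3-dihydrofuran | C1C=CO[C@H]1C(OC)(OC)CO[Si](C(C)C)(C(C)C)C(C)C | intermediate
11 | (2E,6E)-farnesol | CC(C)=CCC/C(C)=C/CC/C(C)=C/CO | starting material
12 | (2E,6E)-farnesyl acetate | CC(C)=CCC/C(C)=C/CC/C(C)=C/COC(C)=O | intermediate
13 | (2E,6E,10E)-12-hydroxy-3,7,11-trimethyldodeca-2,6,10-trien-1-yl acetate | C/C(=C\CC/C(C)=C/CC/C(C)=C/COC(C)=O)CO | intermediate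
14 | (2E,6E,10E)-3,7,11-trimethyl-12-(triisopropylsilyloxy)dodeca-2,6,10-trien-1-yl acetate | C/C(=C\CC/C(C)=C/CC/C(C)=C/COC(C)=O)CO[Si](C(C)C)(C(C)C)C(C)C | intermediate
15 | (2E,6E,10E)-3,7,11-trimethyl-12-(triisopropylsilyloxy)dodeca-2,6,10-trien-1-ol | C/C(=C\CC/C(C)=C/CC/C(C)=C/CO)CO[Si](C(C)C)(C(C)C)C(C)C | intermediate
16 | methanesulfonate of 15 (not isolated) | C/C(=C\CC/C(C)=C/CC/C(C)=C/COS(C)(=O)=O)CO[Si](C(C)C)(C(C)C)C(C)C | intermediate
17 | [(2E,6E,10E)-12-bromo-2,6,10-trimethyldodeca-2,6,10-trienyl]oxytriisopropylsilane | C/C(=C\CC/C(C)=C/CC/C(C)=C/CBr)CO[Si](C(C)C)(C(C)C)C(C)C | intermediate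
18 | triisopropyl{[(2E,6E,10E)-2,6,10-trimethyl-13-(phenylthio)trideca-2,6,10-trienyl]oxy}silane | C/C(=C\CC/C(C)=C/CC/C(C)=C/CCSc1ccccc1)CO[Si](C(C)C)(C(C)C)C(C)C | intermediate
19 | S-methyl-S-phenylsulfonium iodide of 18 (not isolated) | C/C(=C\CC/C(C)=C/CC/C(C)=C/CC[S+](C)c1ccccc1)CO[Si](C(C)C)(C(C)C)C(C)C.[I-] | intermediate
20 | [(2E,6E,10E)-13-iodo-2,6,10-trimethyltrideca-2,6,10-trienyl]oxytriisopropylsilane (ω-TIPS-oxy homofarnesyl iodide) | C/C(=C\CC/C(C)=C/CC/C(C)=C/CCI)CO[Si](C(C)C)(C(C)C)C(C)C | intermediate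
21 | 4-methoxybenzyl alcohol | COc1ccc(CO)cc1 | starting material
22 | 4-methoxybenzyl methylthiomethyl ether | COc1ccc(COCSC)cc1 | intermediate
23 | 4-methoxybenzyl chloromethyl ether | COc1ccc(COCCl)cc1 | intermediate
24 | (R)-5-lithio-2-[1,1-dimethoxy-2-(triisopropylsilyloxy)ethyl]-2,3-dihydrofuran (not isolated) | C1C=C([Li])O[C@H]1C(OC)(OC)CO[Si](C(C)C)(C(C)C)C(C)C | intermediate
25 | ω-TIPS-oxy homofarnesyllithium (not isolated) | C/C(=C\CC/C(C)=C/CC/C(C)=C/CC[Li])CO[Si](C(C)C)(C(C)C)C(C)C | intermediate
26 | lithium bis(ω-TIPS-oxy homofarnesyl)cuprate (not isolated) | [Li+].CC(C)[Si](C(C)C)(C(C)C)OC/C(C)=C/CC/C(C)=C/CC/C(C)=C/CC[Cu-]CC/C=C(C)/CC/C=C(C)/CC/C=C(C)/CO[Si](C(C)C)(C(C)C)C(C)C | intermediate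
27 | dilithium (dihydrofuran-5-yl)bis(homofarnesyl)cuprate (not isolated) | [Li+].[Li+].C1C=C([Cu-2](CC/C=C(C)/CC/C=C(C)/CC/C=C(C)/CO[Si](C(C)C)(C(C)C)C(C)C)CC/C=C(C)/CC/C=C(C)/CC/C=C(C)/CO[Si](C(C)C)(C(C)C)C(C)C)O[C@H]1C(OC)(OC)CO[Si](C(C)C)(C(C)C)C(C)C | intermediate
28 | ring-opened C4-oxido alkenyl(homofarnesyl)cuprate, Cu on C7 cis to C5 (not isolated) | [Li+].[Li+].C/C(=C\CC/C(C)=C/CC/C(C)=C/CC/C(=C/C[C@@H]([O-])C(OC)(OC)CO[Si](C(C)C)(C(C)C)C(C)C)[Cu-]CC/C=C(C)/CC/C=C(C)/CC/C=C(C)/CO[Si](C(C)C)(C(C)C)C(C)C)CO[Si](C(C)C)(C(C)C)C(C)C | intermediate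
29 | (3R,5Z,9E,13E,17E)-2,2-dimethoxy-6-[(4-methoxybenzyloxy)methyl]-10,14,18-trimethyl-1,19-bis(triisopropylsilyloxy)nonadeca-5,9,13,17-tetraen-3-ol | C/C(=C\CC/C(C)=C/CC/C(C)=C/CC/C(=C/C[C@@H](O)C(OC)(OC)CO[Si](C(C)C)(C(C)C)C(C)C)COCc1ccc(OC)cc1)CO[Si](C(C)C)(C(C)C)C(C)C | intermediate
30 | (3R,5Z,9E,13E,17E)-3-hydroxy-6-[(4-methoxybenzyloxy)methyl]-10,14,18-trimethyl-1,19-bis(triisopropylsilyloxy)nonadeca-5,9,13,17-tetraen-2-one | C/C(=C\CC/C(C)=C/CC/C(C)=C/CC/C(=C/C[C@@H](O)C(=O)CO[Si](C(C)C)(C(C)C)C(C)C)COCc1ccc(OC)cc1)CO[Si](C(C)C)(C(C)C)C(C)C | intermediate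
31 | (triphenylphosphoranylidene)acetate of 30 at C4–O (not isolated) | C/C(=C\CC/C(C)=C/CC/C(C)=C/CC/C(=C/C[C@@H](OC(=O)C=P(c1ccccc1)(c1ccccc1)c1ccccc1)C(=O)CO[Si](C(C)C)(C(C)C)C(C)C)COCc1ccc(OC)cc1)CO[Si](C(C)C)(C(C)C)C(C)C | intermediate
32 | (R)-5-[(2Z,6E,10E,14E)-3-[(4-methoxybenzyloxy)methyl]-7,11,15-trimethyl-16-(triisopropylsilyloxy)hexadeca-2,6,10,14-tetraenyl]-4-(triisopropylsilyloxymethyl)furan-2(5H)-one | C/C(=C\CC/C(C)=C/CC/C(C)=C/CC/C(=C/C[C@H]1OC(=O)C=C1CO[Si](C(C)C)(C(C)C)C(C)C)COCc2ccc(OC)cc2)CO[Si](C(C)C)(C(C)C)C(C)C | intermediate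
33 | (R)-5-[(2Z,6E,10E,14E)-3-(hydroxymethyl)-7,11,15-trimethyl-16-(triisopropylsilyloxy)hexadeca-2,6,10,14-tetraenyl]-4-(triisopropylsilyloxymethyl)furan-2(5H)-one | C/C(=C\CC/C(C)=C/CC/C(C)=C/CC/C(=C/C[C@H]1OC(=O)C=C1CO[Si](C(C)C)(C(C)C)C(C)C)CO)CO[Si](C(C)C)(C(C)C)C(C)C | intermediate
34 | hippolide F | C/C(=C\CC/C(C)=C/CC/C(C)=C/CC/C(=C/C[C@H]1OC(=O)C=C1CO)CO)CO | target

**Step count**
Total: 21 steps. Longest linear sequence: 12 steps (steps 1–7 or 8–14, then 17–21).

**Steps most likely to fail**

1. Step 17.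
 - What may go wrong: the reactive α-chloro ether may O-alkylate the freshly liberated C4 alkoxide. The spectator alkyl ligand may couple in place of the alkenyl ligand. Acid traces in the crude chloride may protonate the alkenylcuprate.
 - Fallback: the rearrangement is kept, but the C7–CH2O bond is made by cross-coupling. It sets out from 10 and 20 through cuprate 28.
 - Cuprate 28 is quenched with iodine at −78 °C, a trap to which the alkoxide is indifferent. This should give the (Z)-alkenyl iodide F1, and the spectator ligand returns as iodide 20.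
 - Tributyl[(4-methoxybenzyloxy)methyl]stannane F2 is made from 21 with NaH and (iodomethyl)tributylstannane.
 - Stille coupling of the two (Pd2(dba)3, AsPh3, CuI, LiCl, NMP, 60 °C) retains the olefin geometry and comes back to the route at 29.

2. Step 5.
 - What may go wrong: ketalisation may be sluggish or incomplete, because the oxocarbenium ion is destabilised by two flanking C–O bonds and the ketone is branched. Forcing the reaction risks acid-induced enolisation and erosion of configuration at C4.
 - Fallback: it sets out from 6. Thioketalisation relies on better nucleophiles and a better stabilised cation (1,3-propanedithiol, BF3·OEt2, CH2Cl2, −20 → 0 °C) and should give the 1,3-dithiane F3.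
 - Oxidative solvolysis of the dithiane in methanol (PhI(OCOCF3)2, MeOH, 0 °C) exchanges sulfur for two methoxy groups and comes back to the route at 7.

3. Step 18.
 - What may go wrong: one or both silyl ethers may be lost in competition with ketal hydrolysis, which would expose a second hydroxyl next to the ketone and misdirect step 19. Prolonged acid exposure may isomerise the α-ketol.
 - Fallback: chemoselective hydrolysis is given up. It sets out from 29, which is treated with 1 M HCl in THF–MeOH at rt until the ketal and both silyl ethers are gone, giving the PMB-protected trihydroxy ketone F4.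
 - The two primary hydroxyls are then re-silylated selectively over the hindered secondary C4–OH (TIPSCl, 2.1 equiv, imidazole, CH2Cl2, 0 °C), which comes back to the route at 30.

**Further compounds**
F1 | step 17 | (3R,5Z,9E,13E,17E)-6-iodo-2,2-dimethoxy-10,14,18-trimethyl-1,19-bis(triisopropylsilyloxy)nonadeca-5,9,13,17-tetraen-3-ol | C/C(=C\CC/C(C)=C/CC/C(C)=C/CC/C(I)=C/C[C@@H](O)C(OC)(OC)CO[Si](C(C)C)(C(C)C)C(C)C)CO[Si](C(C)C)(C(C)C)C(C)C
F2 | step 17 | tributyl[(4-methoxybenzyloxy)methyl]stannane | CCCC[Sn](CCCC)(CCCC)COCc1ccc(OC)cc1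
F3 | step 5 | (R)-5-[2-(triisopropylsilyloxymethyl)-1,3-dithian-2-yl]dihydrofuran-2(3H)-one | O=C1CC[C@H](C2(CO[Si](C(C)C)(C(C)C)C(C)C)SCCCS2)O1
F4 | step 18 | (3R,5Z,9E,13E,17E)-1,3,19-trihydroxy-6-[(4-methoxybenzyloxy)methyl]-10,14,18-trimethylnonadeca-5,9,13,17-tetraen-2-one | C/C(=C\CC/C(C)=C/CC/C(C)=C/CC/C(=C/C[C@@H](O)C(=O)CO)COCc1ccc(OC)cc1)CO
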